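## The problem

The target is a (2S)-flavan. Ring A is fused to the oxygen heterocycle ring C, and the catechol ring B sits on C2. Ring A carries a 2-methylbut-3-en-2-yl (1,1-dimethylallyl) group at C6 beside the 7-OH, and ring B carries two 3-methylbut-2-enyl (prenyl) groups at C2′ and C5′, each ortho to one catechol oxygen.

C2 is the only stereocentre, so nothing in the molecule can relay chirality to it and a catalyst or reagent must set it. It is also fragile: the 4′-oxygen lies para to C1′ and can push out O1 as a phenoxide (quinone methide opening) under base or heat, and acid can ionise the same benzylic C2–O1 bond.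

The C6 substituent is a quaternary benzylic carbon. The two ring B prenyl groups are the pattern an aromatic Claisen rearrangement of 3′,4′-bis(1,1-dimethylallyl) ethers leaves, with C2′ crowded between C1′ and C3′.

Groups that will not stand rough treatment:
- the catechol (oxidation);
- the ortho-prenyl phenols (acid closes them to dimethylchromans);
- the terminal vinyl group of the C6 side chain (lost to diimide or hydrogen, so ring C must be saturated before it is installed);
- the benzylic C2–O1 bond (hydrogenolysis).

The key step is possible because C3 and C4 of ring C are plain methylenes. The C3–C4 bond can therefore be carried as a C3=C4 alkene, formed by metathesis between a vinyl group on C4a and the vinyl group of an allyl ether whose carbinol carbon is C2 and whose oxygen is O1. The stereochemical problem then becomes an intermolecular O1–C2 bond formation that a chiral catalyst can control.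

## Retrosynthesis

Target 19 is traced back to its 7-O-methoxymethyl ether 18 by cutting the O7–CH2 acetal bond. An acetal at O7 is preferred to a silyl ether (not distinguishable from the ring B silyl ethers), an ester (would not survive ylide and aryloxide chemistry) or a benzyl ether (hydrogenolysis would take the alkenes). The forward step must free one phenol with dilute acid without closing the ortho-prenyl phenols onto their alkenes.

In 18 the C2′–CH2 and C5′–CH2 bonds are cut together, by a double retro-Claisen step, to the bis(1,1-dimethylallyl) ether 17. The two O–C(CH3)2 bonds of 17 are then cut to catechol 15 and the tertiary allylic carbonate 16. Direct C-prenylation of a catechol would not tell C2′, C5′ and C6′ apart, whereas sigmatropic delivery from each oxygen can reach only its one free ortho carbon. 15 has no ring B side chains. The forward steps need O-selective tert-allylation of both hydroxyls and rearrangement into the crowded C2′ position.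

15 comes from its bis(triisopropylsilyl) ether 14 (two O–Si bonds). 14 is cut at the C6–C(CH3)2 bond to aryl bromide 12 and prenylboronate 13. This cut must follow saturation of ring C, since the terminal vinyl group would not survive reduction of C3=C4. A bromine at C6 holds the place and is already present in commercial aldehyde 1, so no regioselective halogenation is needed. The forward coupling must join the aryl carbon to the tertiary (γ) carbon of the allyl unit.

12 is related to the 2H-chromene 11 by the C3=C4 double bond. The forward step must reduce a styrenic alkene while sparing an aryl bromide and a benzylic ether, which points to diimide.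

In 11 the C3=C4 bond is cut by retro-metathesis to diene 10. Closing the chroman at O1–C2 would mean substitution at an ionisation-prone, electron-rich benzylic carbinol, and closing at O1–C8a would mean an aryl C–O coupling. The chosen cut instead opens ring C at a carbon–carbon bond that carries no stereochemistry, and leaves O1–C2 as an intermolecular ether linkage. 10 is an acyclic union of one ring A and one ring B fragment. The forward reaction must engage only the two terminal alkenes and must not move the new double bond toward C2.

10 is cut at O1–C2 to 2-vinylphenol 3, used as its lithium aryloxide 9, and the linear cinnamyl carbonate 8. A catalytic allylic substitution is preferred to alkylation with a preformed chiral 1-arylallyl electrophile, which would racemise by ionisation. The iridium catalyst must direct attack to the aryl-bearing allyl terminus and give the (S) configuration.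

3 comes from salicylaldehyde 2 by methylenation (C=C bond), and 2 from commercial 5-bromo-2,4-dihydroxybenzaldehyde 1 (O4–CH2 bond). 8 is the tert-butyl carbonate of cinnamyl alcohol 7. 7 comes from ester 6 by reduction, 6 from aldehyde 5 by a two-carbon olefination, and 5 from commercial 3,4-dihydroxybenzaldehyde 4 by silylation. These are routine operations; the only selectivity asked is alkylation of the 4-OH of 1 in preference to the hydrogen-bonded 2-OH.

## Roads not taken

Alternative 1: The cut is at the two aryl–prenyl bonds C2′–CH2 and C5′–CH2, as the defining step. The bis(1,1-dimethylallyl) ether A1, carrying a silyl ether at O7, would be heated so that both allyl groups migrate with allylic transposition to give the 7-O-silyl ether A2 of the target.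
- Merits: both prenyl groups arrive in one metal-free operation with regiochemistry fixed by the ortho relationship. The final step would be a fluoride desilylation, which is gentler to ortho-prenyl phenols than the acid needed for 18; in that respect this road is better.
- Weak points: it does not say how ring C and C2 are made. A silyl group at O7 forces a non-silyl protecting group onto ring B earlier. The crowded C2′ site, migration to the occupied C4′ carbon and exposure of the free 4′-OH to heat are all concentrated in the step on which the plan rests.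
- Comparison: the chosen plan uses the same rearrangement (17 to 18), but as an endgame step and not as the strategic centre, so it inherits the same risk. Against the milder final deprotection of A2 it sets an O7 acetal that is orthogonal to the ring B silyl ethers and stable to the aqueous base of the C6 coupling.

Alternative 2: The cut is at O1–C2 in an oxidative sense. The catechol of diarylpropane A3 would be oxidised with Ag2O to ortho-quinone A4, which tautomerises to para-quinone methide A5. The C8a phenol would add to the methide carbon under a chiral phosphoric acid to give chroman pivalate A6.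
- Merits: an achiral, easily assembled precursor; ring C and C2 formed in one step; no ring B protecting groups; and a short route to the flavan core. If it worked it would be shorter than the chosen plan.
- Weak points: A4 is electrophilic on the ring as well as through its tautomer. The uncatalysed six-membered closure of A5 is fast, so the chiral acid must outrun a racemic background. A6 is itself a catechol that the same oxidant can reoxidise, reopening C2 to racemisation. The electron-rich ring A phenol is also oxidisable. The ring B prenyl groups would still have to be added afterwards by the same ether formation and rearrangement.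
- Comparison: the chosen plan is longer, but its enantiocontrol rests on an allylic etherification with a known nucleophile class, and no oxidant is present near the free phenols.

Alternative 3: The cut is at O1–C8a. The alkoxide of bromo alcohol A7 would displace bromide at C8a under Pd(OAc)2, a bulky di-tert-butylbiarylphosphine and Cs2CO3. The C2–O bond is not broken, so configuration is retained, and the product is the tris(methoxymethyl) ether A8 of the target.
- Merits: full convergence; C2 would be set by asymmetric reduction of an aryl ketone, which is probably more dependable than allylic etherification; no configurationally labile chromene and no alkene reduction, so all three side chains can be in place before ring closure. In stereochemical security and convergence this road is at least equal to the chosen one.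
- Weak points: a secondary benzylic palladium alkoxide can undergo β-hydride elimination to the ketone in competition with C–O reductive elimination. The bromide is electron-rich and ortho-substituted, and the carbinol is flanked by the C2′ prenyl group. Three acetals must then be removed in acid in the presence of three acid-sensitive alkenes. Both fragments must carry their side chains through organometallic fragment syntheses.
- Comparison: the chosen plan sets against it a ring closure that is very reliable for this ring size, a single acetal at the end, and side chains introduced only after the steps they would not survive.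

Key step: step 8

Assumption: the (Sa,Sc,Sc)-phosphoramidite is taken to give the (S)-ether in step 7, by the facial rule of this iridium catalyst family for cinnamyl electrophiles and heteroatom nucleophiles; if the sense were opposite, the mirror-image ligand would be used with no other change. Compounds 13 and 16 are taken as purchasable reagents.

## Route

Step 1
Reactants: 1 5-bromo-2,4-dihydroxybenzaldehyde
Product: 2 5-bromo-2-hydroxy-4-(methoxymethoxy)benzaldehyde
Conditions: MOMCl (1.1 eq), K2CO3 (1.5 eq), acetone, 0 °C → rt
Reagents that add atoms: chloromethyl methyl ether (MOMCl), COCCl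
Why: Williamson O-alkylation; the 2-OH is held in a hydrogen bond to the aldehyde and is the less acidic phenol, so one equivalent of MOMCl should alkylate the 4-OH selectively, as is routine for 2,4-dihydroxybenzaldehydes.

Step 2
Reactants: 2 5-bromo-2-hydroxy-4-(methoxymethoxy)benzaldehyde
Product: 3 4-bromo-5-(methoxymethoxy)-2-vinylphenol
Conditions: Ph3PCH3Br (2.5 eq), KOtBu (2.4 eq), THF, 0 °C → rt
Reagents that add atoms: methyltriphenylphosphonium bromide, C[P+](c1ccccc1)(c1ccccc1)c1ccccc1.[Br-]
Why: Wittig methylenation; the first equivalent of ylide deprotonates the phenol and the second converts the aldehyde into the vinyl group, the standard entry to 2-vinylphenols from salicylaldehydes. The acetal and aryl bromide are inert, and 3 is used promptly to avoid styrene polymerisation.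

Step 3
Reactants: 4 3,4-dihydroxybenzaldehyde
Product: 5 3,4-bis(triisopropylsilyloxy)benzaldehyde
Conditions: i-Pr3SiCl (2.4 eq), imidazole (5 eq), DMF, rt
Reagents that add atoms: chlorotriisopropylsilane, CC(C)[Si](Cl)(C(C)C)C(C)C
Why: Silyl ether formation; triisopropylsilyl is chosen over smaller silyl groups because its aryl ethers should withstand the lithium aryloxide of step 7 and the aqueous phosphate of step 10, yet fall to fluoride in step 11.

Step 4
Reactants: 5 3,4-bis(triisopropylsilyloxy)benzaldehyde
Product: 6 ethyl (E)-3-[3,4-bis(triisopropylsilyloxy)phenyl]acrylate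
Conditions: Ph3P=CHCO2Et (1.2 eq), CH2Cl2, rt
Reagents that add atoms: ethyl (triphenylphosphoranylidene)acetate, CCOC(=O)C=P(c1ccccc1)(c1ccccc1)c1ccccc1
Why: Wittig olefination with a stabilised ylide under neutral conditions, which should give the (E)-cinnamate and leave the base-labile aryl silyl ethers alone.

Step 5
Reactants: 6 ethyl (E)-3-[3,4-bis(triisopropylsilyloxy)phenyl]acrylate
Product: 7 (E)-3-[3,4-bis(triisopropylsilyloxy)phenyl]prop-2-en-1-ol
Conditions: i-Bu2AlH (2.5 eq), CH2Cl2, −78 °C; aq. potassium sodium tartrate
Reagents that add atoms: none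
Why: 1,2-Reduction of the conjugated ester to the allylic alcohol by the aluminium hydride at low temperature; alkene geometry and silyl ethers are unaffected.

Step 6
Reactants: 7 (E)-3-[3,4-bis(triisopropylsilyloxy)phenyl]prop-2-en-1-ol
Product: 8 tert-butyl (E)-3-[3,4-bis(triisopropylsilyloxy)phenyl]allyl carbonate
Conditions: Boc2O (1.2 eq), DMAP (10 mol%), CH2Cl2, 0 °C → rt
Reagents that add atoms: di-tert-butyl dicarbonate (Boc2O), CC(C)(C)OC(=O)OC(=O)OC(C)(C)C
Why: Acylation of the primary alcohol under nucleophilic catalysis; the tert-butyl carbonate is chosen because the tert-butoxide it releases in step 7 neither transesterifies the carbonate nor competes as a nucleophile.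

Step 7
Reactants: 3 4-bromo-5-(methoxymethoxy)-2-vinylphenol; 8 tert-butyl (E)-3-[3,4-bis(triisopropylsilyloxy)phenyl]allyl carbonate
Product: 10 (S)-1-bromo-2-(methoxymethoxy)-5-vinyl-4-{1-[3,4-bis(triisopropylsilyloxy)phenyl]allyloxy}benzene, via lithium aryloxide 9 (not isolated)
Conditions: 3 (1.2 eq), LiN(SiMe3)2 (1.2 eq), THF, 0 °C; then 8, [Ir(cod)Cl]2 (2 mol%), (Sa,Sc,Sc)-O,O′-(1,1′-binaphthyl-2,2′-diyl) N,N-bis(1-phenylethyl)phosphoramidite (4 mol%, pre-activated with n-PrNH2), THF, rt → 40 °C
Reagents that add atoms: none
Why: Iridium-catalysed asymmetric allylic etherification: the cyclometalated iridium–phosphoramidite complex ionises the linear carbonate and the aryloxide attacks the aryl-substituted allyl terminus, so the branched ether forms and C2 is set by the chiral ligand (catalyst control), the (Sa,Sc,Sc) ligand being expected to give (S). 2-Vinylphenols are established nucleophiles in this reaction, and the reaction is stopped at full conversion to limit re-ionisation of the electron-rich product.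

Step 8
Reactants: 10 (S)-1-bromo-2-(methoxymethoxy)-5-vinyl-4-{1-[3,4-bis(triisopropylsilyloxy)phenyl]allyloxy}benzene
Product: 11 (S)-6-bromo-7-(methoxymethoxy)-2-[3,4-bis(triisopropylsilyloxy)phenyl]-2H-chromene
Conditions: second-generation Grubbs catalyst (H2IMes)(PCy3)Cl2Ru=CHPh (3 mol%), 1,4-benzoquinone (10 mol%), CH2Cl2 (0.01 M, degassed), 40 °C, dark
Reagents that add atoms: none
Why: Ring-closing olefin metathesis: the ruthenium benzylidene exchanges onto one terminal alkene of 10, the new alkylidene adds to the other vinyl group to give a ruthenacyclobutane, and cycloreversion releases 11 and Ru=CH2, which returns to the cycle with loss of ethylene. The closest known reaction type is the ring-closing metathesis of 2-vinylphenyl 1-arylallyl ethers to 2-aryl-2H-chromenes, including ethers made by iridium-catalysed allylic etherification. Ring C closes as a six-membered ring by joining the carbon of the C4a vinyl group (C4) to the inner carbon of the allyl ether (C3), an entropically easy closure between two monosubstituted alkenes that escaping ethylene makes irreversible. No stereocentre is formed; C2 comes from step 7 and none of its bonds is made or broken. The step needs chemoselectivity, secured by the substrate holding only these two alkenes (the ring B prenyl groups and the C6 side chain are still absent, bromine standing in at C6), and it needs the C3=C4 bond to stay where it forms. Migration of that bond to C2=C3 by ruthenium hydride decomposition products would give the achiral 4H-chromene, so 1,4-benzoquinone is added as hydride scavenger, the solution is degassed and the reaction is stopped at full conversion. Dilution disfavours cross-metathesis dimers, and 40 °C in the dark avoids electrocyclic opening of the chromene, after which 11 is reduced without storage.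

Step 9
Reactants: 11 (S)-6-bromo-7-(methoxymethoxy)-2-[3,4-bis(triisopropylsilyloxy)phenyl]-2H-chromene
Product: 12 (S)-6-bromo-7-(methoxymethoxy)-2-[3,4-bis(triisopropylsilyloxy)phenyl]chroman
Conditions: 2-nitrobenzenesulfonohydrazide (excess, in portions), Et3N, CH2Cl2, rt, dark
Reagents that add atoms: none
Why: Diimide reduction (concerted syn transfer of two hydrogens from HN=NH generated at room temperature) should saturate the cis-disubstituted C3=C4 bond without hydrogenolysis of the benzylic C2–O1 bond or the aryl bromide, both of which hydrogenation over palladium would endanger. C2 is not involved, and the mild, light-free conditions avoid opening of the chromene before it is reduced.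

Step 10
Reactants: 12 (S)-6-bromo-7-(methoxymethoxy)-2-[3,4-bis(triisopropylsilyloxy)phenyl]chroman; 13 prenylboronic acid pinacol ester
Product: 14 (S)-7-(methoxymethoxy)-6-(2-methylbut-3-en-2-yl)-2-[3,4-bis(triisopropylsilyloxy)phenyl]chroman
Conditions: 13 (1.5 eq), Pd(OAc)2 (3 mol%), electron-poor biarylphosphine of the type (biaryl)P[3,5-(CF3)2C6H3]2 (6 mol%), K3PO4 (aq), THF, 40–60 °C
Reagents that add atoms: none
Why: γ-Selective Suzuki–Miyaura coupling of an allylboronate: transmetalation by an SE2′ path places palladium on the tertiary carbon, and an electron-poor phosphine should make reductive elimination faster than allyl isomerisation, so the aryl–C(CH3)2 bond of the 1,1-dimethylallyl group forms at C6. The triisopropylsilyl ethers, the acetal and C2 should be stable to aqueous phosphate at this temperature.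

Step 11
Reactants: 14 (S)-7-(methoxymethoxy)-6-(2-methylbut-3-en-2-yl)-2-[3,4-bis(triisopropylsilyloxy)phenyl]chroman
Product: 15 (S)-4-[7-(methoxymethoxy)-6-(2-methylbut-3-en-2-yl)chroman-2-yl]benzene-1,2-diol
Conditions: Bu4NF (2.2 eq), AcOH (2.2 eq), THF, 0 °C, Ar
Reagents that add atoms: none
Why: Fluoride cleavage of the two aryl silyl ethers; acetic acid buffers the phenoxides so that the 4′-oxide cannot expel O1 (quinone methide opening at C2) and the catechol is not oxidised. The acetal at O7 is inert to fluoride.

Step 12
Reactants: 15 (S)-4-[7-(methoxymethoxy)-6-(2-methylbut-3-en-2-yl)chroman-2-yl]benzene-1,2-diol; 16 tert-butyl 2-methylbut-3-en-2-yl carbonate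
Product: 17 (S)-7-(methoxymethoxy)-6-(2-methylbut-3-en-2-yl)-2-[3,4-bis(2-methylbut-3-en-2-yloxy)phenyl]chroman
Conditions: 16 (4 eq), Pd(PPh3)4 (10 mol%), THF, 0 °C, Ar
Reagents that add atoms: none
Why: Decarboxylative palladium-catalysed O-allylation (Tsuji–Trost type): zerovalent palladium ionises the tertiary carbonate, the released tert-butoxide deprotonates the phenol, and at low temperature the phenoxide attacks the more substituted allyl terminus. This is the known way to make aryl 1,1-dimethylallyl ethers of phenols and catechols, and excess 16 should carry both hydroxyls through.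

Step 13
Reactants: 17 (S)-7-(methoxymethoxy)-6-(2-methylbut-3-en-2-yl)-2-[3,4-bis(2-methylbut-3-en-2-yloxy)phenyl]chroman
Product: 18 (S)-4-[7-(methoxymethoxy)-6-(2-methylbut-3-en-2-yl)chroman-2-yl]-3,6-bis(3-methylbut-2-en-1-yl)benzene-1,2-diol
Conditions: PhMe (degassed), 110 °C, sealed tube, Ar
Reagents that add atoms: none
Why: Two aromatic Claisen ([3,3]-sigmatropic) rearrangements: the 4′-O-allyl group migrates to its only free ortho carbon C5′ and the 3′-O-allyl group to C2′, each with allylic transposition, so the 1,1-dimethylallyl ethers become prenyl groups and tautomerisation restores the catechol. The geminal methyl groups let such ethers rearrange near 110 °C in neutral solvent, conditions under which the acetal, the C6 vinyl group and C2 should hold.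

Step 14
Reactants: 18 (S)-4-[7-(methoxymethoxy)-6-(2-methylbut-3-en-2-yl)chroman-2-yl]-3,6-bis(3-methylbut-2-en-1-yl)benzene-1,2-diol
Product: 19 (S)-4-[7-hydroxy-6-(2-methylbut-3-en-2-yl)chroman-2-yl]-3,6-bis(3-methylbut-2-en-1-yl)benzene-1,2-diol (CNP0118330.1)
Conditions: HCl (3 M aq)/MeOH, rt, Ar
Reagents that add atoms: none
Why: Acid-catalysed transacetalisation of the aryl methoxymethyl ether to methanol; dilute acid at room temperature is the usual way to free ortho-prenylated phenols from such ethers, since protonation of the trisubstituted alkenes (chroman closure) needs stronger acid or heat. Opening of ring C at C2 in 4′-hydroxyflavans is mainly a base- and heat-driven process, so the stereocentre should hold.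

## Compound list

1 | 5-bromo-2,4-dihydroxybenzaldehyde | O=Cc1cc(Br)c(O)cc1O | starting material
2 | 5-bromo-2-hydroxy-4-(methoxymethoxy)benzaldehyde | O=Cc1cc(Br)c(OCOC)cc1O | intermediate
3 | 4-bromo-5-(methoxymethoxy)-2-vinylphenol | C=Cc1cc(Br)c(OCOC)cc1O | intermediate
4 | 3,4-dihydroxybenzaldehyde | O=Cc1ccc(O)c(O)c1 | starting material
5 | 3,4-bis(triisopropylsilyloxy)benzaldehyde | O=Cc1ccc(O[Si](C(C)C)(C(C)C)C(C)C)c(O[Si](C(C)C)(C(C)C)C(C)C)c1 | intermediate
6 | ethyl (E)-3-[3,4-bis(triisopropylsilyloxy)phenyl]acrylate | CCOC(=O)/C=C/c1ccc(O[Si](C(C)C)(C(C)C)C(C)C)c(O[Si](C(C)C)(C(C)C)C(C)C)c1 | intermediate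
7 | (E)-3-[3,4-bis(triisopropylsilyloxy)phenyl]prop-2-en-1-ol | OC/C=C/c1ccc(O[Si](C(C)C)(C(C)C)C(C)C)c(O[Si](C(C)C)(C(C)C)C(C)C)c1 | intermediate
8 | tert-butyl (E)-3-[3,4-bis(triisopropylsilyloxy)phenyl]allyl carbonate | CC(C)(C)OC(=O)OC/C=C/c1ccc(O[Si](C(C)C)(C(C)C)C(C)C)c(O[Si](C(C)C)(C(C)C)C(C)C)c1 | intermediate
9 | lithium 4-bromo-5-(methoxymethoxy)-2-vinylphenoxide | C=Cc1cc(Br)c(OCOC)cc1[O-].[Li+] | intermediate
10 | (S)-1-bromo-2-(methoxymethoxy)-5-vinyl-4-{1-[3,4-bis(triisopropylsilyloxy)phenyl]allyloxy}benzene | C=Cc1cc(Br)c(OCOC)cc1O[C@H](c1ccc(O[Si](C(C)C)(C(C)C)C(C)C)c(O[Si](C(C)C)(C(C)C)C(C)C)c1)C=C | intermediate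
11 | (S)-6-bromo-7-(methoxymethoxy)-2-[3,4-bis(triisopropylsilyloxy)phenyl]-2H-chromene | Brc1cc2c(cc1OCOC)O[C@H](c1ccc(O[Si](C(C)C)(C(C)C)C(C)C)c(O[Si](C(C)C)(C(C)C)C(C)C)c1)C=C2 | intermediate
12 | (S)-6-bromo-7-(methoxymethoxy)-2-[3,4-bis(triisopropylsilyloxy)phenyl]chroman | Brc1cc2c(cc1OCOC)O[C@H](c1ccc(O[Si](C(C)C)(C(C)C)C(C)C)c(O[Si](C(C)C)(C(C)C)C(C)C)c1)CC2 | intermediate
13 | prenylboronic acid pinacol ester | CC(C)=CCB1OC(C)(C)C(C)(C)O1 | starting material
14 | (S)-7-(methoxymethoxy)-6-(2-methylbut-3-en-2-yl)-2-[3,4-bis(triisopropylsilyloxy)phenyl]chroman | C=CC(C)(C)c1cc2c(cc1OCOC)O[C@H](c1ccc(O[Si](C(C)C)(C(C)C)C(C)C)c(O[Si](C(C)C)(C(C)C)C(C)C)c1)CC2 | intermediate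
15 | (S)-4-[7-(methoxymethoxy)-6-(2-methylbut-3-en-2-yl)chroman-2-yl]benzene-1,2-diol | C=CC(C)(C)c1cc2c(cc1OCOC)O[C@H](c1ccc(O)c(O)c1)CC2 | intermediate
16 | tert-butyl 2-methylbut-3-en-2-yl carbonate | C=CC(C)(C)OC(=O)OC(C)(C)C | starting material
17 | (S)-7-(methoxymethoxy)-6-(2-methylbut-3-en-2-yl)-2-[3,4-bis(2-methylbut-3-en-2-yloxy)phenyl]chroman | C=CC(C)(C)c1cc2c(cc1OCOC)O[C@H](c1ccc(OC(C)(C)C=C)c(OC(C)(C)C=C)c1)CC2 | intermediate
18 | (S)-4-[7-(methoxymethoxy)-6-(2-methylbut-3-en-2-yl)chroman-2-yl]-3,6-bis(3-methylbut-2-en-1-yl)benzene-1,2-diol | C=CC(C)(C)c1cc2c(cc1OCOC)O[C@H](c1cc(CC=C(C)C)c(O)c(O)c1CC=C(C)C)CC2 | intermediate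
19 | (S)-4-[7-hydroxy-6-(2-methylbut-3-en-2-yl)chroman-2-yl]-3,6-bis(3-methylbut-2-en-1-yl)benzene-1,2-diol | C=CC(C)(C)c1cc2c(cc1O)O[C@H](c1cc(CC=C(C)C)c(O)c(O)c1CC=C(C)C)CC2 | target

## Step count and least certain steps

Total step count: 14. Longest linear sequence: 12 steps (steps 3 to 14, from 4); the ring A branch (steps 1 and 2) joins at step 7.

Step 8 (key step). The likely failure is migration of the new C3=C4 double bond into conjugation with O1 and the C2 aryl group, caused by ruthenium hydride species as the catalyst decays; this erases C2. A slower erosion by reversible electrocyclic opening of the chromene under light or heat is also possible. The fallback accepts the loss and restores C2 afterwards. It sets out from 11 (of any enantiomeric purity, or the crude metathesis mixture), which is isomerised fully with RuHCl(CO)(PPh3)3 in toluene at 80 °C to 6-bromo-7-(methoxymethoxy)-2-[3,4-bis(triisopropylsilyloxy)phenyl]-4H-chromene F1. The enol ether double bond of F1 is then hydrogenated with a cationic iridium complex [Ir(cod)(L)][B(3,5-(CF3)2C6H3)4] (L = chiral phosphinooxazoline, enantiomer chosen for the (S) product; H2 50 bar, CH2Cl2), a known way to 2-arylchromans that spares aryl bromides. It comes back to the route at 12.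

Step 7. The likely failure is re-ionisation of the product ether by the iridium catalyst, since the ether has an electron-rich aryl group and an aryloxide leaving group; this leads to loss of enantiomeric purity and drift to the linear cinnamyl ether. Slow attack by the ortho-substituted aryloxide is a second risk. The fallback forms the same O1–C2 bond by substitution with inversion. It sets out from 5: addition of CH2=CHMgBr (THF, −78 °C) gives racemic 1-[3,4-bis(triisopropylsilyloxy)phenyl]prop-2-en-1-ol F2. Sharpless kinetic resolution (Ti(OiPr)4, D-(−)-diisopropyl tartrate as indicated by the usual mnemonic, t-BuOOH, CH2Cl2, −20 °C) consumes the (S)-alcohol and leaves (R)-1-[3,4-bis(triisopropylsilyloxy)phenyl]prop-2-en-1-ol F3. Mitsunobu etherification of F3 with phenol 3 (PPh3, diisopropyl azodicarboxylate, toluene, −20 °C) comes back to the route at 10.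

Step 10. The likely failures are isomerisation of the first-formed tertiary allylpalladium species to the primary one before reductive elimination (giving the linear prenyl arene), slow transmetalation beside the ortho acetal, and protodebromination. The fallback builds the quaternary carbon first and the alkene last. It sets out from 12: palladium-catalysed α-arylation of the Reformatsky reagent BrZnC(CH3)2CO2Et (from ethyl 2-bromoisobutyrate and Zn; Pd(dba)2, P(t-Bu)3, THF, rt) gives ethyl 2-{(S)-7-(methoxymethoxy)-2-[3,4-bis(triisopropylsilyloxy)phenyl]chroman-6-yl}-2-methylpropanoate F4. Reduction with i-Bu2AlH gives 2-{(S)-7-(methoxymethoxy)-2-[3,4-bis(triisopropylsilyloxy)phenyl]chroman-6-yl}-2-methylpropan-1-ol F5. Dess–Martin oxidation gives 2-{(S)-7-(methoxymethoxy)-2-[3,4-bis(triisopropylsilyloxy)phenyl]chroman-6-yl}-2-methylpropanal F6. Wittig methylenation of F6 (Ph3PCH3Br, KOtBu, THF) comes back to the route at 14.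

Step 13. The likely failure is migration of the 3′-O-allyl group to the occupied C4′ carbon in place of the crowded C2′, followed by a Cope shift to C6′ or by intramolecular Diels–Alder trapping of the dienone by the neighbouring allyl ether. Thermal opening of ring C once the 4′-OH is free is a further risk. The fallback introduces the two prenyl groups one at a time, so that no dienone carries a second allyl ether. It sets out from 15, and both regioisomeric series converge:
- One equivalent of 16 under the step 12 conditions gives (S)-2-(3-hydroxy-4-{(S)-chromanyl})phenyl-type monoethers, namely 5-[(S)-7-(methoxymethoxy)-6-(2-methylbut-3-en-2-yl)chroman-2-yl]-2-hydroxyphenyl 2-methylbut-3-en-2-yl ether F7 (ether at O3′) and 4-[(S)-7-(methoxymethoxy)-6-(2-methylbut-3-en-2-yl)chroman-2-yl]-2-hydroxyphenyl 2-methylbut-3-en-2-yl ether F8 (ether at O4′).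
- Heating (toluene, 110 °C) rearranges these to the 2′-prenyl catechol F9 and the 5′-prenyl catechol F10.
- In each, the hydroxyl not flanked by the new prenyl group is the more accessible, so a second etherification should give the 2′-prenyl 4′-O-(1,1-dimethylallyl) ether F11 and the 5′-prenyl 3′-O-(1,1-dimethylallyl) ether F12.
- A second rearrangement of F11 and F12 comes back to the route at 18.

Step 14. The likely failures are acid-induced closure of the ortho-prenyl phenols onto their alkenes (dimethylchroman formation), addition of methanol to the alkenes, or ionisation at C2. The fallback exchanges the acetal for a silyl ether without protic acid. It sets out from 18: Et3SiOTf and 2,2′-bipyridyl (CH2Cl2, 0 °C), a known conversion of aryl methoxymethyl ethers into aryl triethylsilyl ethers, would also silylate the catechol and give the tris(triethylsilyl) ether of the target F13. Buffered fluoride (Bu4NF, AcOH, THF, 0 °C) then comes back to the route at 19.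

## Further compounds

F1 | step 8 | 6-bromo-7-(methoxymethoxy)-2-[3,4-bis(triisopropylsilyloxy)phenyl]-4H-chromene | Brc1cc2c(cc1OCOC)OC(c1ccc(O[Si](C(C)C)(C(C)C)C(C)C)c(O[Si](C(C)C)(C(C)C)C(C)C)c1)=CC2
F2 | step 7 | racemic 1-[3,4-bis(triisopropylsilyloxy)phenyl]prop-2-en-1-ol | C=CC(O)c1ccc(O[Si](C(C)C)(C(C)C)C(C)C)c(O[Si](C(C)C)(C(C)C)C(C)C)c1
F3 | step 7 | (R)-1-[3,4-bis(triisopropylsilyloxy)phenyl]prop-2-en-1-ol | C=C[C@@H](O)c1ccc(O[Si](C(C)C)(C(C)C)C(C)C)c(O[Si](C(C)C)(C(C)C)C(C)C)c1
F4 | step 10 | ethyl 2-{(S)-7-(methoxymethoxy)-2-[3,4-bis(triisopropylsilyloxy)phenyl]chroman-6-yl}-2-methylpropanoate | CCOC(=O)C(C)(C)c1cc2c(cc1OCOC)O[C@H](c1ccc(O[Si](C(C)C)(C(C)C)C(C)C)c(O[Si](C(C)C)(C(C)C)C(C)C)c1)CC2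
F5 | step 10 | 2-{(S)-7-(methoxymethoxy)-2-[3,4-bis(triisopropylsilyloxy)phenyl]chroman-6-yl}-2-methylpropan-1-ol | OCC(C)(C)c1cc2c(cc1OCOC)O[C@H](c1ccc(O[Si](C(C)C)(C(C)C)C(C)C)c(O[Si](C(C)C)(C(C)C)C(C)C)c1)CC2
F6 | step 10 | 2-{(S)-7-(methoxymethoxy)-2-[3,4-bis(triisopropylsilyloxy)phenyl]chroman-6-yl}-2-methylpropanal | O=CC(C)(C)c1cc2c(cc1OCOC)O[C@H](c1ccc(O[Si](C(C)C)(C(C)C)C(C)C)c(O[Si](C(C)C)(C(C)C)C(C)C)c1)CC2
F7 | step 13 | (S)-2-hydroxy-5-[7-(methoxymethoxy)-6-(2-methylbut-3-en-2-yl)chroman-2-yl]phenyl 2-methylbut-3-en-2-yl ether (O3′ monoether) | C=CC(C)(C)c1cc2c(cc1OCOC)O[C@H](c1ccc(O)c(OC(C)(C)C=C)c1)CC2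
F8 | step 13 | (S)-2-hydroxy-4-[7-(methoxymethoxy)-6-(2-methylbut-3-en-2-yl)chroman-2-yl]phenyl 2-methylbut-3-en-2-yl ether (O4′ monoether) | C=CC(C)(C)c1cc2c(cc1OCOC)O[C@H](c1ccc(OC(C)(C)C=C)c(O)c1)CC2
F9 | step 13 | (S)-4-[7-(methoxymethoxy)-6-(2-methylbut-3-en-2-yl)chroman-2-yl]-3-(3-methylbut-2-en-1-yl)benzene-1,2-diol (2′-prenyl catechol) | C=CC(C)(C)c1cc2c(cc1OCOC)O[C@H](c1ccc(O)c(O)c1CC=C(C)C)CC2
F10 | step 13 | (S)-5-[7-(methoxymethoxy)-6-(2-methylbut-3-en-2-yl)chroman-2-yl]-3-(3-methylbut-2-en-1-yl)benzene-1,2-diol (5′-prenyl catechol) | C=CC(C)(C)c1cc2c(cc1OCOC)O[C@H](c1cc(CC=C(C)C)c(O)c(O)c1)CC2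
F11 | step 13 | (S)-3-[7-(methoxymethoxy)-6-(2-methylbut-3-en-2-yl)chroman-2-yl]-2-(3-methylbut-2-en-1-yl)-6-(2-methylbut-3-en-2-yloxy)phenol (2′-prenyl, O4′ ether) | C=CC(C)(C)c1cc2c(cc1OCOC)O[C@H](c1ccc(OC(C)(C)C=C)c(O)c1CC=C(C)C)CC2
F12 | step 13 | (S)-4-[7-(methoxymethoxy)-6-(2-methylbut-3-en-2-yl)chroman-2-yl]-2-(3-methylbut-2-en-1-yl)-6-(2-methylbut-3-en-2-yloxy)phenol (5′-prenyl, O3′ ether) | C=CC(C)(C)c1cc2c(cc1OCOC)O[C@H](c1cc(CC=C(C)C)c(O)c(OC(C)(C)C=C)c1)CC2
F13 | step 14 | (S)-6-(2-methylbut-3-en-2-yl)-2-[2,5-bis(3-methylbut-2-en-1-yl)-3,4-bis(triethylsilyloxy)phenyl]-7-(triethylsilyloxy)chroman | C=CC(C)(C)c1cc2c(cc1O[Si](CC)(CC)CC)O[C@H](c1cc(CC=C(C)C)c(O[Si](CC)(CC)CC)c(O[Si](CC)(CC)CC)c1CC=C(C)C)CC2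
A1 | alternative 1 | (S)-7-(tert-butyldimethylsilyloxy)-6-(2-methylbut-3-en-2-yl)-2-[3,4-bis(2-methylbut-3-en-2-yloxy)phenyl]chroman | C=CC(C)(C)c1cc2c(cc1O[Si](C)(C)C(C)(C)C)O[C@H](c1ccc(OC(C)(C)C=C)c(OC(C)(C)C=C)c1)CC2
A2 | alternative 1 | (S)-4-[7-(tert-butyldimethylsilyloxy)-6-(2-methylbut-3-en-2-yl)chroman-2-yl]-3,6-bis(3-methylbut-2-en-1-yl)benzene-1,2-diol | C=CC(C)(C)c1cc2c(cc1O[Si](C)(C)C(C)(C)C)O[C@H](c1cc(CC=C(C)C)c(O)c(O)c1CC=C(C)C)CC2
A3 | alternative 2 | 4-[3-(3,4-dihydroxyphenyl)propyl]-5-hydroxy-2-(2-methylbut-3-en-2-yl)phenyl pivalate | C=CC(C)(C)c1cc(CCCc2ccc(O)c(O)c2)c(O)cc1OC(=O)C(C)(C)C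
A4 | alternative 2 | 4-[3-(3,4-dioxocyclohexa-1,5-dien-1-yl)propyl]-5-hydroxy-2-(2-methylbut-3-en-2-yl)phenyl pivalate (ortho-quinone) | C=CC(C)(C)c1cc(CCCC2=CC(=O)C(=O)C=C2)c(O)cc1OC(=O)C(C)(C)C
A5 | alternative 2 | 5-hydroxy-4-[3-(3-hydroxy-4-oxocyclohexa-2,5-dien-1-ylidene)propyl]-2-(2-methylbut-3-en-2-yl)phenyl pivalate (para-quinone methide) | C=CC(C)(C)c1cc(CCC=C2C=CC(=O)C(O)=C2)c(O)cc1OC(=O)C(C)(C)C
A6 | alternative 2 | (S)-2-(3,4-dihydroxyphenyl)-6-(2-methylbut-3-en-2-yl)chroman-7-yl pivalate | C=CC(C)(C)c1cc2c(cc1OC(=O)C(C)(C)C)O[C@H](c1ccc(O)c(O)c1)CC2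
A7 | alternative 3 | (S)-1-[3,4-bis(methoxymethoxy)-2,5-bis(3-methylbut-2-en-1-yl)phenyl]-3-[2-bromo-4-(methoxymethoxy)-5-(2-methylbut-3-en-2-yl)phenyl]propan-1-ol | C=CC(C)(C)c1cc(CC[C@H](O)c2cc(CC=C(C)C)c(OCOC)c(OCOC)c2CC=C(C)C)c(Br)cc1OCOC
A8 | alternative 3 | (S)-7-(methoxymethoxy)-6-(2-methylbut-3-en-2-yl)-2-[3,4-bis(methoxymethoxy)-2,5-bis(3-methylbut-2-en-1-yl)phenyl]chroman | C=CC(C)(C)c1cc2c(cc1OCOC)O[C@H](c1cc(CC=C(C)C)c(OCOC)c(OCOC)c1CC=C(C)C)CC2
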